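**Plan**

- Retrosynthetic cuts, in order: the O–CH3 bond of the vinylogous ester; the benzenoid ring of the naphthoquinone (C12–C8a and C15–C4a, Diels–Alder then aromatization); the C12=C13 and C14=C15 alkenes (two Wittig reactions); the C8–C9 bond of ring B; the C9–C10 and C5–C6 bonds on ring A; ring A itself (Michael/aldol annulation).
- Forward order: ring A is made first, its two arms are attached and the C1 carbonyl is removed, ring B is closed onto the alkyne, the arene ring is grown on the finished decalin, and the quinone ring arrives intact with the dienophile.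
- Enabling feature: the exocyclic C8=C17 methylene beside the C9 stereocentre of ring B is what a C9 radical leaves after 6-exo attack on a C8≡C17 alkyne held by C5 of ring A.
- Stereochemistry: C4 from the chiral amine catalyst; C5 by copper-mediated addition anti to CH2OTBDPS; C10 by aldol attack anti to the C5 chain; C9 in the chair-like radical closure; the 12E alkene from a stabilized ylide.

Key step: step 10

Assumption: compounds 7, 10 and 24 and the ylide Ph3P=C(CH3)CHO are taken as catalogue chemicals; locants C1–C20 are labdane locants, and quinone locants are marked as such.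

**Step 1**
Reactants: 1 methyl 3-hydroxy-2-methylpropanoate (racemic)
Product: 2 methyl 3-[(tert-butyldiphenylsilyl)oxy]-2-methylpropanoate (racemic)
Conditions: TBDPSCl, imidazole, DMF, 25 °C
Reagents that add atoms: tert-butyl(chloro)diphenylsilane, CC(C)(C)[Si](Cl)(c1ccccc1)c1ccccc1
Why: Imidazole-promoted silylation of a primary alcohol; the stereocentre is racemic and is erased in step 3, so no control is needed.

**Step 2**
Reactants: 2 methyl 3-[(tert-butyldiphenylsilyl)oxy]-2-methylpropanoate
Product: 3 3-[(tert-butyldiphenylsilyl)oxy]-2-methylpropanal (racemic)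
Conditions: i-Bu2AlH, CH2Cl2, −78 °C; Rochelle salt work-up
Reagents that add atoms: none
Why: Partial ester reduction, in which the tetrahedral aluminium hemiacetal survives at low temperature and releases the aldehyde on work-up.

**Step 3**
Reactants: 3 3-[(tert-butyldiphenylsilyl)oxy]-2-methylpropanal; 4 ethyl vinyl ketone
Product: 6 (S)-4-{[(tert-butyldiphenylsilyl)oxy]methyl}-2,4-dimethylcyclohex-2-en-1-one, via keto aldehyde 5 (not isolated)
Conditions: N-(4-dodecylphenylsulfonyl)pyrrolidine-2-carboxamide (20 mol %, the enantiomer that delivers 4S), BnNH2, 4 Å molecular sieves, ClCH2CH2Cl, 25 °C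
Reagents that add atoms: none
Why: Amine-catalysed asymmetric Michael addition of the α-branched aldehyde (as its enamine) to the vinyl ketone followed by intramolecular aldol condensation (organocatalytic Robinson-type annulation), in which the enamine face selected by the chiral sulfonamide should set quaternary C4 as S.

**Step 4**
Reactants: 6 (S)-4-{[(tert-butyldiphenylsilyl)oxy]methyl}-2,4-dimethylcyclohex-2-en-1-one; 7 (4-bromobut-1-yn-1-yl)trimethylsilane
Product: 9 (3R,4S)-4-{[(tert-butyldiphenylsilyl)oxy]methyl}-2,4-dimethyl-1-[(trimethylsilyl)oxy]-3-[4-(trimethylsilyl)but-3-yn-1-yl]cyclohex-1-ene, via [4-(trimethylsilyl)but-3-yn-1-yl]magnesium bromide 8 (not isolated)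
Conditions: 7, Mg, THF, 25 °C; then 6, CuBr·SMe2 (10 mol %), TMSCl, THF, −78 to −40 °C; Et3N
Reagents that add atoms: chlorotrimethylsilane, C[Si](C)(C)Cl
Why: Copper-catalysed conjugate addition of a Grignard reagent with silyl trapping of the enolate; the nucleophile should enter C5 axially, anti to the larger pseudoaxial CH2OTBDPS group, so the chain ends trans to C18 and cis to the C4 methyl.

**Step 5**
Reactants: 9 ring A trimethylsilyl enol ether; 10 3-[(tert-butyldimethylsilyl)oxy]propanal
Product: 11 ring A β-hydroxy ketone (C1 ketone; C10 bears CH3 and CH(OH)CH2CH2OTBS; C9 epimers)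
Conditions: BF3·OEt2, CH2Cl2, −78 °C; aq. NaHCO3
Reagents that add atoms: none
Why: Mukaiyama aldol addition of the tetrasubstituted enol silane to the activated aldehyde; attack anti to the neighbouring C5 chain should set quaternary C10 with the C9 arm trans to the butynyl arm, and the C9 carbinol configuration is immaterial because C9 later becomes a radical.

**Step 6**
Reactants: 11 ring A β-hydroxy ketone
Product: 12 C1 tosylhydrazone of 11
Conditions: TsNHNH2, EtOH, 60 °C
Reagents that add atoms: 4-methylbenzenesulfonohydrazide, Cc1ccc(cc1)S(=O)(=O)NN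
Why: Tosylhydrazone formation by condensation at the only carbonyl group, under neutral conditions that spare both silyl ethers and the silyl alkyne.

**Step 7**
Reactants: 12 C1 tosylhydrazone
Product: 13 ring A alcohol with C1 as CH2 (trimethylsilyl alkyne; C9 epimers)
Conditions: catecholborane, CHCl3, 0 °C; then NaOAc·3H2O, 60 °C
Reagents that add atoms: none
Why: Caglioti-type deoxygenation in the Kabalka variant, in which hydroboration of C=N, acetate-induced loss of sulfinate and extrusion of N2 from the diazene leave a methylene at C1 without touching the alkyne.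

**Step 8**
Reactants: 13 ring A alcohol (trimethylsilyl alkyne)
Product: 14 ring A alcohol with terminal alkyne (C9 epimers)
Conditions: K2CO3 (cat.), MeOH, 25 °C
Reagents that add atoms: none
Why: Base-catalysed methanolysis of the alkynyl C–Si bond (protodesilylation), to which alkyl silyl ethers are inert.

**Step 9**
Reactants: 14 ring A alcohol with terminal alkyne
Product: 15 O-C9 imidazole-1-carbothioate of 14 (C9 epimers)
Conditions: 1,1'-thiocarbonyldiimidazole, 4-(dimethylamino)pyridine (cat.), toluene, 80 °C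
Reagents that add atoms: 1,1'-thiocarbonyldiimidazole, S=C(n1ccnc1)n1ccnc1
Why: Thioacylation of the secondary alcohol (Barton–McCombie activation) under neutral conditions, chosen over an alkoxide-based xanthate synthesis so that the silyl group cannot migrate from O12 to O9.

**Step 10**
Reactants: 15 O-C9 imidazole-1-carbothioate
Product: 16 12-[(tert-butyldimethylsilyl)oxy]-18-[(tert-butyldiphenylsilyl)oxy]-13,14,15,16-tetranor-ent-labd-8(17)-ene
Conditions: Bu3SnH and 2,2'-azobis(2-methylpropanenitrile) added over 8 h by syringe pump, toluene (0.005 M), 100 °C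
Reagents that add atoms: none
Why: The stannyl radical adds to the thiocarbonyl group and the C9–O bond fragments to give the secondary C9 radical, which adds to the inner alkyne carbon C8; the C17 vinyl radical then takes hydrogen from the stannane to leave the C8=C17 methylene. The closest known reaction type is the tin hydride mediated cyclization of alkyl radicals onto terminal alkynes to give methylenecyclohexanes. Ring B closes in the 6-exo-dig mode, the 7-endo path being stereoelectronically disfavoured. C9 is set by substrate control: ring A holds the butynyl and C9 arms trans-diequatorial, so only a chair-like transition state leading to the trans-decalin is open, and in it the C11 arm sits pseudo-equatorial, which leaves H9 axial and cis to H5. The step needs ring closure to outrun hydrogen transfer to the open-chain radical and stannyl addition to the alkyne; the two quaternary carbons flanking C5 pre-organize the chain and slow addition keeps the stannane concentration low. Both C9 epimers of 15 converge on the same radical.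

**Step 11**
Reactants: 16 bis-silyl ether of the decalin core
Product: 17 18-[(tert-butyldiphenylsilyl)oxy]-13,14,15,16-tetranor-ent-labd-8(17)-en-12-ol
Conditions: camphor-10-sulfonic acid (cat.), MeOH/CH2Cl2, 0 °C
Reagents that add atoms: none
Why: Acid-catalysed methanolysis removes the unhindered primary TBS ether much faster than the neopentyl TBDPS ether, and the catalytic acid at 0 °C should not move the exocyclic alkene.

**Step 12**
Reactants: 17 C12 alcohol
Product: 18 18-[(tert-butyldiphenylsilyl)oxy]-13,14,15,16-tetranor-ent-labd-8(17)-en-12-al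
Conditions: 1,1,1-triacetoxy-1,1-dihydro-1,2-benziodoxol-3(1H)-one (Dess–Martin periodinane), CH2Cl2, 0 to 25 °C
Reagents that add atoms: none
Why: Dess–Martin oxidation of a primary alcohol to the aldehyde under mild conditions that leave the alkene and the silyl ether alone.

**Step 13**
Reactants: 18 C12 aldehyde
Product: 19 (12E)-18-[(tert-butyldiphenylsilyl)oxy]-15-nor-ent-labda-8(17),12-dien-14-al
Conditions: Ph3P=C(CH3)CHO, toluene, 90 °C
Reagents that add atoms: 2-(triphenylphosphoranylidene)propanal, CC(C=O)=P(c1ccccc1)(c1ccccc1)c1ccccc1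
Why: Wittig olefination with a stabilized formyl ylide, which should give the E trisubstituted enal.

**Step 14**
Reactants: 19 (12E)-enal
Product: 20 (12E)-18-[(tert-butyldiphenylsilyl)oxy]-ent-labda-8(17),12,14-triene
Conditions: Ph3PCH3Br, KOtBu, THF, 0 °C
Reagents that add atoms: methyltriphenylphosphonium bromide, C[P+](c1ccccc1)(c1ccccc1)c1ccccc1.[Br-]
Why: Wittig methylenation of the enal carbonyl completes the diene without touching the C12=C13 geometry.

**Step 15**
Reactants: 20 silyl-protected triene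
Product: 21 (12E)-ent-labda-8(17),12,14-trien-18-ol
Conditions: Bu4NF, THF, 50 °C
Reagents that add atoms: none
Why: Fluoride-mediated cleavage of the silyl ether, to which the hydrocarbon triene is inert.

**Step 16**
Reactants: 21 triene alcohol
Product: 22 (12E)-ent-labda-8(17),12,14-trien-18-al
Conditions: 1,1,1-triacetoxy-1,1-dihydro-1,2-benziodoxol-3(1H)-one (Dess–Martin periodinane), CH2Cl2, 0 to 25 °C
Reagents that add atoms: none
Why: Dess–Martin oxidation of the neopentyl primary alcohol to an aldehyde that has no α-hydrogen and therefore cannot epimerize.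

**Step 17**
Reactants: 22 triene aldehyde
Product: 23 (12E)-ent-labda-8(17),12,14-trien-18-oic acid
Conditions: NaClO2, NaH2PO4, 2-methylbut-2-ene, t-BuOH/H2O, 25 °C
Reagents that add atoms: sodium chlorite, [Na+].[O-]Cl=O
Why: Pinnick oxidation of the hindered aldehyde, with 2-methylbut-2-ene scavenging hypochlorous acid so that the diene and the exocyclic alkene are spared.

**Step 18**
Reactants: 24 3-methoxy-2-methylphenol
Product: 25 2-methoxy-3-methyl-1,4-benzoquinone
Conditions: (KSO3)2NO, KH2PO4 buffer, H2O/acetone, 25 °C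
Reagents that add atoms: potassium nitrosodisulfonate, [K+].[K+].[O]N(S(=O)(=O)[O-])S(=O)(=O)[O-]
Why: Teuber oxidation, in which Fremy's salt converts a phenol with a free para position into the para-quinone.

**Step 19**
Reactants: 23 (12E)-ent-labda-8(17),12,14-trien-18-oic acid; 25 2-methoxy-3-methyl-1,4-benzoquinone
Product: 27 O-methyl ether of the target (2-methoxy-3,7-dimethyl-1,4-naphthoquinone carrying the decalin acid through C11 at C8), via Diels–Alder adduct 26 (not isolated)
Conditions: toluene, 90 °C; then 2,3-dichloro-5,6-dicyano-1,4-benzoquinone (DDQ), 25 °C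
Reagents that add atoms: none
Why: Diels–Alder cycloaddition at the unsubstituted quinone double bond followed by enolization and DDQ dehydrogenation to the naphthoquinone; the quinone C4 carbonyl is deactivated as a vinylogous ester, so quinone C5 is the electrophilic carbon and should bond to the unhindered C15 terminus of the 1-alkyl diene, which places C12 next to the carbonyl flanked by the methoxy carbon.

**Step 20**
Reactants: 27 O-methyl ether of the target
Product: 28 CNP0259461.3
Conditions: NaOH, MeOH/H2O, 25 °C; then aq. HCl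
Reagents that add atoms: sodium hydroxide, [Na+].[OH-]
Why: Vinylogous ester hydrolysis by addition–elimination of hydroxide at the methoxy-bearing quinone carbon, followed by acidification of the carboxylate and the hydroxyquinone.

**Compound list**

1 | methyl 3-hydroxy-2-methylpropanoate (racemic) | COC(=O)C(C)CO | starting material
2 | methyl 3-[(tert-butyldiphenylsilyl)oxy]-2-methylpropanoate (racemic) | COC(=O)C(C)CO[Si](c1ccccc1)(c1ccccc1)C(C)(C)C | intermediate
3 | 3-[(tert-butyldiphenylsilyl)oxy]-2-methylpropanal (racemic) | O=CC(C)CO[Si](c1ccccc1)(c1ccccc1)C(C)(C)C | intermediate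
4 | ethyl vinyl ketone (pent-1-en-3-one) | CCC(=O)C=C | starting material
5 | (R)-2-{[(tert-butyldiphenylsilyl)oxy]methyl}-2-methyl-5-oxoheptanal (Michael adduct) | O=C[C@@](C)(CO[Si](c1ccccc1)(c1ccccc1)C(C)(C)C)CCC(=O)CC | intermediate
6 | (S)-4-{[(tert-butyldiphenylsilyl)oxy]methyl}-2,4-dimethylcyclohex-2-en-1-one (ring A enone; the quaternary carbon is C4) | O=C1CC[C@](C)(CO[Si](c2ccccc2)(c2ccccc2)C(C)(C)C)C=C1C | intermediate
7 | (4-bromobut-1-yn-1-yl)trimethylsilane | C[Si](C)(C)C#CCCBr | starting material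
8 | [4-(trimethylsilyl)but-3-yn-1-yl]magnesium bromide | C[Si](C)(C)C#CCC[Mg]Br | intermediate
9 | (3R,4S)-4-{[(tert-butyldiphenylsilyl)oxy]methyl}-2,4-dimethyl-1-[(trimethylsilyl)oxy]-3-[4-(trimethylsilyl)but-3-yn-1-yl]cyclohex-1-ene (butynyl chain trans to CH2OTBDPS, cis to the C4 methyl) | C[Si](C)(C)C#CCC[C@H]1C(C)=C(O[Si](C)(C)C)CC[C@]1(C)CO[Si](c1ccccc1)(c1ccccc1)C(C)(C)C | intermediate
10 | 3-[(tert-butyldimethylsilyl)oxy]propanal | O=CCCO[Si](C)(C)C(C)(C)C | starting material
11 | 4-{[(tert-butyldiphenylsilyl)oxy]methyl}-2-{3-[(tert-butyldimethylsilyl)oxy]-1-hydroxypropyl}-2,4-dimethyl-3-[4-(trimethylsilyl)but-3-yn-1-yl]cyclohexan-1-one; the hydroxypropyl arm and CH2OTBDPS are both trans to the butynyl chain, both ring methyls cis to it; carbinol carbon C9 as a mixture of epimers | C[Si](C)(C)C#CCC[C@H]1[C@@](C)(C(=O)CC[C@]1(C)CO[Si](c1ccccc1)(c1ccccc1)C(C)(C)C)C(O)CCO[Si](C)(C)C(C)(C)C | intermediate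
12 | 4-methylbenzenesulfonylhydrazone of 11 at the ring carbonyl C1 (ring configuration as in 11; C9 epimers) | C[Si](C)(C)C#CCC[C@H]1[C@@](C)(C(=NNS(=O)(=O)c2ccc(C)cc2)CC[C@]1(C)CO[Si](c1ccccc1)(c1ccccc1)C(C)(C)C)C(O)CCO[Si](C)(C)C(C)(C)C | intermediate
13 | 3-[(tert-butyldimethylsilyl)oxy]-1-{3-{[(tert-butyldiphenylsilyl)oxy]methyl}-1,3-dimethyl-2-[4-(trimethylsilyl)but-3-yn-1-yl]cyclohexyl}propan-1-ol (ring configuration as in 11; C9 epimers) | C[Si](C)(C)C#CCC[C@H]1[C@@](C)(CCC[C@]1(C)CO[Si](c1ccccc1)(c1ccccc1)C(C)(C)C)C(O)CCO[Si](C)(C)C(C)(C)C | intermediate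
14 | 1-{2-(but-3-yn-1-yl)-3-{[(tert-butyldiphenylsilyl)oxy]methyl}-1,3-dimethylcyclohexyl}-3-[(tert-butyldimethylsilyl)oxy]propan-1-ol (ring configuration as in 11; C9 epimers) | C#CCC[C@H]1[C@@](C)(CCC[C@]1(C)CO[Si](c1ccccc1)(c1ccccc1)C(C)(C)C)C(O)CCO[Si](C)(C)C(C)(C)C | intermediate
15 | O-C9 1H-imidazole-1-carbothioate of 14 (radical precursor; C9 epimers) | C#CCC[C@H]1[C@@](C)(CCC[C@]1(C)CO[Si](c1ccccc1)(c1ccccc1)C(C)(C)C)C(OC(=S)n1ccnc1)CCO[Si](C)(C)C(C)(C)C | intermediate
16 | 12-[(tert-butyldimethylsilyl)oxy]-18-[(tert-butyldiphenylsilyl)oxy]-13,14,15,16-tetranor-ent-labd-8(17)-ene (trans-decalin; 5β-H, 9β-H, 10α-CH3, 4α-CH3, 4β-CH2OSi) | C=C1CC[C@H]2[C@@](C)(CCC[C@]2(C)CO[Si](c2ccccc2)(c2ccccc2)C(C)(C)C)[C@@H]1CCO[Si](C)(C)C(C)(C)C | intermediate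
17 | 18-[(tert-butyldiphenylsilyl)oxy]-13,14,15,16-tetranor-ent-labd-8(17)-en-12-ol | C=C1CC[C@H]2[C@@](C)(CCC[C@]2(C)CO[Si](c2ccccc2)(c2ccccc2)C(C)(C)C)[C@@H]1CCO | intermediate
18 | 18-[(tert-butyldiphenylsilyl)oxy]-13,14,15,16-tetranor-ent-labd-8(17)-en-12-al | C=C1CC[C@H]2[C@@](C)(CCC[C@]2(C)CO[Si](c2ccccc2)(c2ccccc2)C(C)(C)C)[C@@H]1CC=O | intermediate
19 | (12E)-18-[(tert-butyldiphenylsilyl)oxy]-15-nor-ent-labda-8(17),12-dien-14-al | C=C1CC[C@H]2[C@@](C)(CCC[C@]2(C)CO[Si](c2ccccc2)(c2ccccc2)C(C)(C)C)[C@@H]1C/C=C(\C)C=O | intermediate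
20 | (12E)-18-[(tert-butyldiphenylsilyl)oxy]-ent-labda-8(17),12,14-triene | C=C1CC[C@H]2[C@@](C)(CCC[C@]2(C)CO[Si](c2ccccc2)(c2ccccc2)C(C)(C)C)[C@@H]1C/C=C(\C)C=C | intermediate
21 | (12E)-ent-labda-8(17),12,14-trien-18-ol | C=C1CC[C@H]2[C@@](C)(CCC[C@]2(C)CO)[C@@H]1C/C=C(\C)C=C | intermediate
22 | (12E)-ent-labda-8(17),12,14-trien-18-al | C=C1CC[C@H]2[C@@](C)(CCC[C@]2(C)C=O)[C@@H]1C/C=C(\C)C=C | intermediate
23 | (12E)-ent-labda-8(17),12,14-trien-18-oic acid | C=C1CC[C@H]2[C@@](C)(CCC[C@]2(C)C(=O)O)[C@@H]1C/C=C(\C)C=C | intermediate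
24 | 3-methoxy-2-methylphenol | COc1cccc(O)c1C | starting material
25 | 2-methoxy-3-methyl-1,4-benzoquinone | COC1=C(C)C(=O)C=CC1=O | intermediate
26 | cis-fused Diels–Alder adduct: 2-methoxy-3,7-dimethyl-4a,5,8,8a-tetrahydro-1,4-naphthoquinone carrying the decalin acid through C11 at C8 (mixture of diastereomers at C8, C4a and C8a) | C=C1CC[C@H]2[C@@](C)(CCC[C@]2(C)C(=O)O)[C@@H]1CC1C(C)=CCC2C1C(=O)C(OC)=C(C)C2=O | intermediate
27 | O-methyl ether of the target: 2-methoxy-3,7-dimethyl-1,4-naphthoquinone carrying the ent-labdane decalin (8(17)-ene, C18 acid) through C11 at C8 | C=C1CC[C@H]2[C@@](C)(CCC[C@]2(C)C(=O)O)[C@@H]1Cc1c(C)ccc2c1C(=O)C(OC)=C(C)C2=O | intermediate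
28 | CNP0259461.3: 2-hydroxy-3,7-dimethyl-1,4-naphthoquinone carrying the ent-labdane decalin (8(17)-ene, C18 acid; 5β-H, 9β-H, 10α-CH3) through C11 at C8 | C=C1CC[C@H]2[C@@](C)(CCC[C@]2(C)C(=O)O)[C@@H]1Cc1c(C)ccc2c1C(=O)C(O)=C(C)C2=O | target

**Count and risks**

Total step count: 20. Longest linear sequence: 19 steps (steps 1–17, 19 and 20); step 18 is a one-step side branch.

The three steps most likely to fail:

Step 3. The enamine of an aldehyde with two alkyl-type α-substituents may form with little geometric preference, and silanolate may be lost from it, so C4 could be set with low enantiomeric purity or the aldehyde consumed by elimination. The fallback sets out from 4 and comes back at 6. Ethyl vinyl ketone 4 would be silylated (TBSOTf, Et3N) to (Z)-3-[(tert-butyldimethylsilyl)oxy]penta-1,3-diene F1. An enantioselective Diels–Alder reaction of F1 with methacrolein, catalysed by the triflimide-activated 1-(2-methylphenyl)-3,3-diphenyl-tetrahydropyrrolo[1,2-c][1,3,2]oxazaborole (the antipode that gives 1S), should set the quaternary carbon in (1S)-4-[(tert-butyldimethylsilyl)oxy]-1,5-dimethylcyclohex-3-ene-1-carbaldehyde F2. NaBH4 reduction and mild acid hydrolysis of the enol ether would give (4S)-4-(hydroxymethyl)-2,4-dimethylcyclohexan-1-one F3, and silylation with TBDPSCl the ketone (4S)-4-{[(tert-butyldiphenylsilyl)oxy]methyl}-2,4-dimethylcyclohexan-1-one F4. Thermodynamic enol silylation (TMSCl, NaI, Et3N) to the tetrasubstituted trimethylsilyl enol ether F5 and Saegusa–Ito oxidation with Pd(OAc)2 would return enone 6.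

Step 4. The copper reagent may discriminate poorly between the methyl face and the silyloxymethyl face at the neopentyl β-carbon, so the C5 epimer could form in quantity. The fallback sets out from 7 (through its Grignard reagent 8) and from 4, and comes back at 9. Reagent 8 would be formylated with DMF to 5-(trimethylsilyl)pent-4-ynal F6 and olefinated with Ph3P=C(CH3)CHO to (E)-2-methyl-7-(trimethylsilyl)hept-2-en-6-ynal F7. An enantioselective Diels–Alder reaction of F7 with the diene F1 of the preceding fallback, under the same oxazaborolidinium catalyst, would fix the C4/C5 relationship stereospecifically from the E geometry of the dienophile, giving the formyl enol silane adduct F8 (C10 epimers). NaBH4 reduction and mild acid hydrolysis would give the hydroxy ketone F9, silylation with TBDPSCl the ketone F10, and thermodynamic enol silylation (TMSCl, NaI, Et3N) the enol silane 9.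

Step 19. The C12 alkyl group and the C13 methyl group polarize the diene in opposite senses, so the cycloaddition may proceed in both orientations and give the regioisomeric naphthoquinone alongside 27. The fallback sets out from 18 and comes back at 27. Aldehyde 18 would be olefinated with Ph3P=C(CH3)C(O)CH3 to the (12E)-14-ketone F11 and converted (TBSOTf, Et3N) into the 14-silyloxy triene F12, whose enol ether makes C15 the unambiguous nucleophilic terminus. Cycloaddition with 25 would give the adduct F13 and DDQ dehydrogenation the 6-silyloxy naphthoquinone F14. Bu4NF would remove both silyl groups to give the phenol alcohol F15; phenol-selective triflation (PhNTf2, Et3N) would give the aryl triflate F16; reduction with Pd(OAc)2, 1,1'-bis(diphenylphosphino)ferrocene, HCO2H and Et3N would give the C18 alcohol F17. Dess–Martin oxidation to the aldehyde F18 and NaClO2 oxidation would then give 27.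

**Further compounds**

F1 | step 3 | (Z)-3-[(tert-butyldimethylsilyl)oxy]penta-1,3-diene | C/C=C(\O[Si](C)(C)C(C)(C)C)C=C
F2 | step 3 | (1S)-4-[(tert-butyldimethylsilyl)oxy]-1,5-dimethylcyclohex-3-ene-1-carbaldehyde (C5 epimers) | O=C[C@]1(C)CC(C)C(O[Si](C)(C)C(C)(C)C)=CC1
F3 | step 3 | (4S)-4-(hydroxymethyl)-2,4-dimethylcyclohexan-1-one (C2 epimers) | OC[C@]1(C)CC(C)C(=O)CC1
F4 | step 3 | (4S)-4-{[(tert-butyldiphenylsilyl)oxy]methyl}-2,4-dimethylcyclohexan-1-one (C2 epimers) | CC(C)(C)[Si](OC[C@]1(C)CC(C)C(=O)CC1)(c1ccccc1)c1ccccc1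
F5 | step 3 | (4S)-4-{[(tert-butyldiphenylsilyl)oxy]methyl}-2,4-dimethyl-1-[(trimethylsilyl)oxy]cyclohex-1-ene | CC(C)(C)[Si](OC[C@]1(C)CC(C)=C(O[Si](C)(C)C)CC1)(c1ccccc1)c1ccccc1
F6 | step 4 | 5-(trimethylsilyl)pent-4-ynal | C[Si](C)(C)C#CCCC=O
F7 | step 4 | (E)-2-methyl-7-(trimethylsilyl)hept-2-en-6-ynal | C[Si](C)(C)C#CCC/C=C(\C)C=O
F8 | step 4 | 4-[(tert-butyldimethylsilyl)oxy]-1,5-dimethyl-6-[4-(trimethylsilyl)but-3-yn-1-yl]cyclohex-3-ene-1-carbaldehyde (formyl trans to the butynyl chain; C5 epimers) | C[Si](C)(C)C#CCC[C@H]1C(C)C(O[Si](C)(C)C(C)(C)C)=CC[C@]1(C)C=O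
F9 | step 4 | 4-(hydroxymethyl)-2,4-dimethyl-3-[4-(trimethylsilyl)but-3-yn-1-yl]cyclohexan-1-one (hydroxymethyl trans to the butynyl chain; C2 epimers) | C[Si](C)(C)C#CCC[C@H]1C(C)C(=O)CC[C@]1(C)CO
F10 | step 4 | 4-{[(tert-butyldiphenylsilyl)oxy]methyl}-2,4-dimethyl-3-[4-(trimethylsilyl)but-3-yn-1-yl]cyclohexan-1-one (silyloxymethyl trans to the butynyl chain; C2 epimers) | C[Si](C)(C)C#CCC[C@H]1C(C)C(=O)CC[C@]1(C)CO[Si](c1ccccc1)(c1ccccc1)C(C)(C)C
F11 | step 19 | (12E)-18-[(tert-butyldiphenylsilyl)oxy]-ent-labda-8(17),12-dien-14-one | C=C1CC[C@H]2[C@@](C)(CCC[C@]2(C)CO[Si](c2ccccc2)(c2ccccc2)C(C)(C)C)[C@@H]1C/C=C(\C)C(C)=O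
F12 | step 19 | (12E)-14-[(tert-butyldimethylsilyl)oxy]-18-[(tert-butyldiphenylsilyl)oxy]-ent-labda-8(17),12,14-triene | C=C1CC[C@H]2[C@@](C)(CCC[C@]2(C)CO[Si](c2ccccc2)(c2ccccc2)C(C)(C)C)[C@@H]1C/C=C(\C)C(=C)O[Si](C)(C)C(C)(C)C
F13 | step 19 | cis-fused adduct of F12 and 25: 6-[(tert-butyldimethylsilyl)oxy]-2-methoxy-3,7-dimethyl-4a,5,8,8a-tetrahydro-1,4-naphthoquinone carrying the 18-silyloxy decalin through C11 at C8 (diastereomer mixture) | C=C1CC[C@H]2[C@@](C)(CCC[C@]2(C)CO[Si](c2ccccc2)(c2ccccc2)C(C)(C)C)[C@@H]1CC1C(C)=C(O[Si](C)(C)C(C)(C)C)CC2C1C(=O)C(OC)=C(C)C2=O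
F14 | step 19 | 6-[(tert-butyldimethylsilyl)oxy]-2-methoxy-3,7-dimethyl-1,4-naphthoquinone carrying the 18-[(tert-butyldiphenylsilyl)oxy] decalin through C11 at C8 | C=C1CC[C@H]2[C@@](C)(CCC[C@]2(C)CO[Si](c2ccccc2)(c2ccccc2)C(C)(C)C)[C@@H]1Cc1c(C)c(O[Si](C)(C)C(C)(C)C)cc2c1C(=O)C(OC)=C(C)C2=O
F15 | step 19 | 6-hydroxy-2-methoxy-3,7-dimethyl-1,4-naphthoquinone carrying the 18-hydroxy decalin through C11 at C8 | C=C1CC[C@H]2[C@@](C)(CCC[C@]2(C)CO)[C@@H]1Cc1c(C)c(O)cc2c1C(=O)C(OC)=C(C)C2=O
F16 | step 19 | 6-trifluoromethanesulfonate of F15 | C=C1CC[C@H]2[C@@](C)(CCC[C@]2(C)CO)[C@@H]1Cc1c(C)c(OS(=O)(=O)C(F)(F)F)cc2c1C(=O)C(OC)=C(C)C2=O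
F17 | step 19 | 2-methoxy-3,7-dimethyl-1,4-naphthoquinone carrying the 18-hydroxy decalin through C11 at C8 | C=C1CC[C@H]2[C@@](C)(CCC[C@]2(C)CO)[C@@H]1Cc1c(C)ccc2c1C(=O)C(OC)=C(C)C2=O
F18 | step 19 | 2-methoxy-3,7-dimethyl-1,4-naphthoquinone carrying the 18-oxo decalin through C11 at C8 | C=C1CC[C@H]2[C@@](C)(CCC[C@]2(C)C=O)[C@@H]1Cc1c(C)ccc2c1C(=O)C(OC)=C(C)C2=O
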